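(Readings and results stem from a simulated flask on assumed constants; the scatter is artificial.)

In a one-step world, with a single first-order step from substrate to product, the rate scales with the amount present, so the percent converted at a given time does not depend on the charge. Each step proposed here has a single reactant: substrate goes reversibly to intermediate A and to intermediate B, intermediate A reversibly to intermediate C, intermediate A to side product, and intermediates A and C to target. Taking each of them to be first order, the same holds for the whole scheme, and the alpha flask, with twice the charge, can continue the gamma flask past its last reading.

| flask | substrate | remark | time |
|---|---|---|---|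
| gamma | 0.019 M | the very flask that is asked about, followed so far |  |
| alpha | 0.038 M | run made earlier |  |
| flask | 0.019 M |  | 15 min |

- gamma (time / min: target / %, intermediate B / %): 0.667: 0, 20.6; 1.33: 1.2, 30.9; 2.00: 3.3, 35.9; 2.50: 2.4, 40.5
- alpha (time / min: target / %, intermediate B / %): 4.00: 3.5, 46.1; 8.00: 7.9, 47.6; 12.0: 10.8, 45.3; 15.0: 12.5, 45.0

(each reading ± 1 percentage point)

* the state of affairs at 15 min: stopped, and by what, or still going (all of the substrate has reacted / it is still moving / forward and back rates have come level)
* target at 15 min, in percent of the substrate charged
* intermediate B at 15 min, in percent of the substrate charged
* intermediate A at 15 min, in percent of the substrate charged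

- the numbers in the tables scatter with a standard deviation of 1 percentage point
- steps that have been proposed: substrate <-> intermediate A; substrate <-> intermediate B; intermediate A -> side product; intermediate A <-> intermediate C; intermediate C -> target; intermediate A -> target
- the reaction counts as stopped when no species that holds the substrate changes by six tenths of a point or more over the second half of the time

We read the two tables as one curve: the gamma flask's last intermediate B, 40.5% at 2.50 min, is still rising towards the alpha flask's first, 46.1% at 4.00 min. Further down the alpha table, intermediate B goes from 47.6% at 8.00 min to 45.0% at 15.0 min, while target stands higher at the end than at 8.00 min, going from 7.9% to 12.5%, so we expect the gamma flask to be still moving at 15 min.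

Now the balance of the substrate, the one thing charged. Alpha's last row leaves 42.5% of the charge in no column, and we call this the unread remainder: the charge minus target minus intermediate B. At 8.00 min it was 44.5%. Our own reckoning takes alpha's last target and intermediate B for the gamma flask and puts intermediate A somewhere inside the remainder, which it shares with substrate, intermediate C and side product.

The forecast says it is still moving, with target 12.6% (11.3% to 13.8%), intermediate B 45% (43.5% to 46.5%) and intermediate A 10% (3% to 22%), the last being, in its words, “a rough guess”.

    substrate ⇌ intermediate A (K = 0.700, k = 0.0130 s⁻¹)
    substrate ⇌ intermediate B (K = 2.20, k = 0.00770 s⁻¹)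
    intermediate A → side product (k = 7.80 × 10⁻⁴ s⁻¹)
    intermediate A ⇌ intermediate C (K = 0.330, k = 7.20 × 10⁻⁴ s⁻¹)
    intermediate C → target (k = 3.50 × 10⁻⁴ s⁻¹)
    intermediate A → target (k = 8.60 × 10⁻⁴ s⁻¹)

At 15 min the gamma flask stands thus: it is still moving, with target 13.0%, intermediate B 42.9% and intermediate A 11.7%, so its unread remainder is 44.1% against the 42.5% read from alpha. In the gamma flask, each step taken net, intermediate A was made 3.78 times as fast as it was used up at 0.713 min, but at 15.0 min it is made more slowly than it is used up, the ratio being 0.837. Left until 1.0 h, the same flask holds target 34.7%, above the high end of the forecast's range for 15 min. The 42.5% read from alpha, taken from the charge together with that flask's intermediate B of 20.7%, gives target 36.8%, against the 34.7% it holds.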